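**Plan**

1. Numbering used throughout: C1 quaternary carbon (methyl C15), C2 and C3 ring CH2, C4 isopropyl carbinol, C5 ring-fusion CH, C6 ester carbinol, C7 CH2, C8 (bears exocyclic C14), C9 free carbinol, C10 CH2; α is the face of H5, β the face of C15.
2. Retrosynthesis: cut the vanillate C–O bond at O6, the C8=C14 methylene and the C9–H bond (back to a 6,9-diketone); then cut ring bond C1–C10 together with a transient C5–C9 bond (photocycloaddition and retro-aldol); then C6–C7 (Grignard addition) and C5=C1 (aldol condensation of ozonised terpinen-4-ol).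
3. Enabling feature: O6 and O9 are 1,4-related across C7–C8 and quaternary C1 is β to C6, so the seven-membered ring C1–C5–C6–C7–C8–C9–C10 is the retro-aldol form of a cyclobutanol C1–C10–C9–C5 fused to a cyclopentanone C5–C6–C7–C8–C9.
4. Forward order: cyclopentene ring by aldol condensation, chain joined at C6, then cyclobutane and transient cyclopentanone by [2+2] and their merger into the seven-membered ring; afterwards C6 reduction, vanilloylation, C8 methylenation, C9 reduction and deprotection.
5. Stereochemistry: C4 from (S)-terpinen-4-ol; C1 from the face of the photocycloaddition (anti to the C4 silyloxy group); C5 by thermodynamic protonation to the trans fusion; C6 by hydride delivery from the 4β-hydroxyl; C9 by catalyst control with the (R)-oxazaborolidine.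

Key step: step 8

Remark: (S)-(+)-terpinen-4-ol of high enantiomeric purity and (4-bromobut-1-yn-1-yl)trimethylsilane are taken as purchased; locants in the names of 5 to 25 follow the numbering of the plan where "route numbering" is stated.

**Step 1**
Reactants: 1 (S)-(+)-terpinen-4-ol
Product: 2 (S)-terpinen-4-ol triethylsilyl ether
Conditions: Et3SiOTf, 2,6-lutidine, CH2Cl2, 0 °C → rt
Reagents that add atoms: triethylsilyl trifluoromethanesulfonate, CC[Si](CC)(CC)OS(=O)(=O)C(F)(F)F
Why: Silylation of a hindered tertiary alcohol with a silyl triflate and 2,6-lutidine (silyl ether protection) is routine; the ether prevents hemiketal formation and β-elimination after ring cleavage and later serves as the face-shielding group, and the carbinol stereocentre of 1 is untouched.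

**Step 2**
Reactants: 2 (S)-terpinen-4-ol triethylsilyl ether
Product: 4 (3S)-6-oxo-3-(propan-2-yl)-3-(triethylsilyloxy)heptanal, via ozonide 3 (not isolated)
Conditions: O3, CH2Cl2, −78 °C; then PPh3, −78 °C → rt
Reagents that add atoms: ozone, [O-][O+]=O
Why: Ozonolysis with reductive work-up cleaves the only C=C bond to the 1,6-keto aldehyde; silyl ethers tolerate ozone at −78 °C and the quaternary carbinol centre is not affected.

**Step 3**
Reactants: 4 (3S)-6-oxo-3-(propan-2-yl)-3-(triethylsilyloxy)heptanal
Product: 5 (5R)-2-methyl-5-(propan-2-yl)-5-(triethylsilyloxy)cyclopent-1-ene-1-carbaldehyde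
Conditions: piperidine, AcOH (cat.), toluene, 60 °C
Reagents that add atoms: none
Why: Amine-catalysed intramolecular aldol condensation: the aldehyde forms the enamine faster than the ketone, its α-carbon (C5) attacks the methyl ketone carbon (C1) in a 5-(enolexo)-exo-trig closure and dehydration gives the tetrasubstituted cyclopentenecarbaldehyde rather than the acetylcyclopentene regioisomer; no stereocentre is formed.

**Step 4**
Reactants: 5 (5R)-2-methyl-5-(propan-2-yl)-5-(triethylsilyloxy)cyclopent-1-ene-1-carbaldehyde and 6 (4-bromobut-1-yn-1-yl)trimethylsilane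
Product: 8 1-[(5R)-2-methyl-5-(propan-2-yl)-5-(triethylsilyloxy)cyclopent-1-en-1-yl]-5-(trimethylsilyl)pent-4-yn-1-ol (both C6 epimers), via Grignard reagent 7 (not isolated)
Conditions: 6, Mg, THF, rt; then 5, THF, −78 → 0 °C; aq. NH4Cl
Reagents that add atoms: none
Why: Grignard 1,2-addition to the enal, whose fully substituted β-carbon disfavours conjugate addition; the silyl cap keeps the alkyne C–H from quenching the reagent, and the new C6 carbinol centre (either epimer) is erased in step 5.

**Step 5**
Reactants: 8 1-[(5R)-2-methyl-5-(propan-2-yl)-5-(triethylsilyloxy)cyclopent-1-en-1-yl]-5-(trimethylsilyl)pent-4-yn-1-ol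
Product: 9 1-[(5R)-2-methyl-5-(propan-2-yl)-5-(triethylsilyloxy)cyclopent-1-en-1-yl]-5-(trimethylsilyl)pent-4-yn-1-one
Conditions: Dess–Martin periodinane, CH2Cl2, 0 °C → rt
Reagents that add atoms: none
Why: Dess–Martin oxidation of the secondary allylic alcohol to the conjugated ketone proceeds under near-neutral conditions that leave the tertiary silyl ether and the silylalkyne intact.

**Step 6**
Reactants: 9 1-[(5R)-2-methyl-5-(propan-2-yl)-5-(triethylsilyloxy)cyclopent-1-en-1-yl]-5-(trimethylsilyl)pent-4-yn-1-one
Product: 10 1-[(5R)-2-methyl-5-(propan-2-yl)-5-(triethylsilyloxy)cyclopent-1-en-1-yl]pent-4-yn-1-one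
Conditions: K2CO3, MeOH, 0 °C → rt
Reagents that add atoms: none
Why: Methanolysis of the C(sp)–SiMe3 bond with K2CO3 (alkynylsilane protodesilylation) is selective over the far more hindered tertiary Si–O bond.

**Step 7**
Reactants: 10 1-[(5R)-2-methyl-5-(propan-2-yl)-5-(triethylsilyloxy)cyclopent-1-en-1-yl]pent-4-yn-1-one
Product: 11 5-[(5R)-2-methyl-5-(propan-2-yl)-5-(triethylsilyloxy)cyclopent-1-en-1-yl]-5-oxopent-1-en-2-yl acetate
Conditions: AcOH, [RuCl2(p-cymene)]2 (cat.), P(2-furyl)3 (cat.), Na2CO3 (cat.), toluene, 50 °C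
Reagents that add atoms: acetic acid, CC(=O)O
Why: Ruthenium-catalysed Markovnikov hydro-acyloxylation of a terminal alkyne: acetate attacks the internal carbon (C9) of the metal-bound alkyne and protodemetalation gives the 1-alken-2-yl acetate, the phosphine and carbonate being chosen for the geminal rather than the anti-Markovnikov enol ester.

**Step 8**
Reactants: 11 5-[(5R)-2-methyl-5-(propan-2-yl)-5-(triethylsilyloxy)cyclopent-1-en-1-yl]-5-oxopent-1-en-2-yl acetate
Product: 14 trans-fused 4β-(triethylsilyloxy)-4α-isopropyl-1β-methyl-5αH-hydroazulene-6,9-dione (bicyclo[5.3.0]decane skeleton; route numbering), via photoadduct 12 (not isolated), via cyclobutanol 13 (not isolated)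
Conditions: hν (365 nm, Pyrex), degassed MeCN, rt; then MeOH, K2CO3, 0 °C
Reagents that add atoms: none
Why: Irradiation into the n→π* band gives the triplet 1-acylcyclopentene, which bonds C5 to C9 (1,5-closure, 5-exo-trig, giving the transient cyclopentanone C5–C6–C7–C8–C9) and then joins C1 to C10 by recombination of the 1,4-diradical to close the cyclobutane; methanolysis of the tertiary cyclobutyl acetate unmasks a β-hydroxy ketone whose strain-driven retro-aldol cleaves C5–C9, so that the four- and five-membered rings merge into the seven-membered ring (net a 7-endo union of C10 with C1) and the C5 enolate is protonated by methanol. The closest known reaction types are the intramolecular [2+2] photocycloaddition of 1-acylcycloalkenes with alkenes tethered through the acyl group and the de Mayo retro-aldol fragmentation of β-acyloxy cyclobutyl ketones. C1 is set by the face of cycloaddition: the triethylsilyl group sits anti to the isopropyl group and hence under the β face of the cyclopentene, so the alkene should add from the α face and C10 ends up trans to O4 (the cis fusion of the cyclobutane follows from geometry). C5 is set after the fragmentation by thermodynamic protonation, equilibration through the enolate favouring the trans ring fusion (H5 α) in which C6 lies cis to the silyloxy group and not to the isopropyl group. The step needs the straight and not the crossed adduct, which the three-atom tether between C5 and C9 secures (rule of five), and it needs protonation of the C5 enolate to outrun loss of silanolate from C4, which methanol as proton source and a weak base at 0 °C secure.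

**Step 9**
Reactants: 14 trans-fused 4β-(triethylsilyloxy)-4α-isopropyl-1β-methyl-5αH-hydroazulene-6,9-dione
Product: 15 trans-fused 4β-hydroxy-4α-isopropyl-1β-methyl-5αH-hydroazulene-6,9-dione
Conditions: HF·pyridine, pyridine, THF, 0 °C → rt
Reagents that add atoms: none
Why: Fluoride-driven Si–O cleavage with pyridine-buffered HF·pyridine removes the triethylsilyl ether without the base that would trigger retro-aldol opening of the C4–C5 bond or the strong acid that would dehydrate the β-hydroxy ketone; no stereocentre changes.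

**Step 10**
Reactants: 15 trans-fused 4β-hydroxy-4α-isopropyl-1β-methyl-5αH-hydroazulene-6,9-dione
Product: 16 4β,6α-dihydroxy-4α-isopropyl-1β-methyl-5αH-hydroazulen-9-one
Conditions: Me4NBH(OAc)3, MeCN/AcOH, −30 → −20 °C
Reagents that add atoms: none
Why: Hydroxyl-directed reduction of a β-hydroxy ketone with Me4NBH(OAc)3 (Evans–Saksena reduction): acetate exchange at the 4β-hydroxyl and intramolecular hydride transfer through a chair-like six-membered transition state deliver hydride to the β face of C6, the face on which O4 lies in the trans-fused skeleton and which external hydrides avoid, so that the 6α-alcohol (H6 anti to H5) results, while the C9 ketone, which has no β-hydroxyl, is not reduced by this mild borohydride.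

**Step 11**
Reactants: 17 vanillic acid
Product: 19 4-(tert-butyldimethylsilyloxy)-3-methoxybenzoic acid, via bis-silyl ester 18 (not isolated)
Conditions: t-BuMe2SiCl, imidazole, DMF, rt; then AcOH, THF/H2O, rt
Reagents that add atoms: tert-butyldimethylsilyl chloride, CC(C)(C)[Si](C)(C)Cl
Why: Silylation of phenol and carboxylic acid followed by selective hydrolysis of the much more labile silyl ester (phenol protection) leaves the free acid with the phenol masked as a fluoride-labile aryl silyl ether.

**Step 12**
Reactants: 19 4-(tert-butyldimethylsilyloxy)-3-methoxybenzoic acid and 16 4β,6α-dihydroxy-4α-isopropyl-1β-methyl-5αH-hydroazulen-9-one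
Product: 21 6α-[4-(tert-butyldimethylsilyloxy)-3-methoxybenzoyloxy]-4β-hydroxy-4α-isopropyl-1β-methyl-5αH-hydroazulen-9-one, via acid chloride 20 (not isolated)
Conditions: 19, (COCl)2, DMF (cat.), CH2Cl2, 0 °C → rt, evaporate; then 16, Et3N, DMAP, CH2Cl2, 0 °C → rt
Reagents that add atoms: none
Why: Acid chloride formation (oxalyl chloride with catalytic DMF) and DMAP-catalysed acylation esterify only the secondary 6α-hydroxyl, because the tertiary 4β-hydroxyl is too hindered to react and the C9 ketone is inert; the C6 configuration is retained since the C6–O bond is not broken.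

**Step 13**
Reactants: 21 6α-[4-(tert-butyldimethylsilyloxy)-3-methoxybenzoyloxy]-4β-hydroxy-4α-isopropyl-1β-methyl-5αH-hydroazulen-9-one
Product: 23 6α-[4-(tert-butyldimethylsilyloxy)-3-methoxybenzoyloxy]-4β-hydroxy-4α-isopropyl-1β-methyl-8-methylidene-5αH-hydroazulen-9-one, via Mannich base 22 (not isolated)
Conditions: (CH2O)n, i-Pr2NH·CF3CO2H, CF3CO2H (cat.), THF, 65 °C
Reagents that add atoms: formaldehyde (as paraformaldehyde), C=O
Why: Mannich-type α-methylenation: the enol of the C9 ketone adds to the iminium ion formed from formaldehyde and diisopropylamine at the less hindered α-carbon C8 (C10 is neopentylic, next to quaternary C1) and the Mannich base loses the amine by β-elimination to the exocyclic enone; the C8 centre of the intermediate is destroyed in the elimination.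

**Step 14**
Reactants: 23 6α-[4-(tert-butyldimethylsilyloxy)-3-methoxybenzoyloxy]-4β-hydroxy-4α-isopropyl-1β-methyl-8-methylidene-5αH-hydroazulen-9-one
Product: 24 6α-[4-(tert-butyldimethylsilyloxy)-3-methoxybenzoyloxy]-4α-isopropyl-1β-methyl-8-methylidene-5αH-hydroazulene-4β,9α-diol
Conditions: (R)-2-methyl-CBS-oxazaborolidine, catecholborane, toluene, −78 °C
Reagents that add atoms: none
Why: Corey–Bakshi–Shibata reduction: the (R)-oxazaborolidine binds the enone with the 1,1-disubstituted alkenyl branch (C8) as the large group and delivers hydride from catecholborane in a 1,2-fashion to the β face of C9, which sets the 9α-hydroxyl (9S) by catalyst control against the modest substrate bias of the axial C15 methyl, and catecholborane at −78 °C leaves the ester and the exocyclic alkene alone.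

**Step 15**
Reactants: 24 6α-[4-(tert-butyldimethylsilyloxy)-3-methoxybenzoyloxy]-4α-isopropyl-1β-methyl-8-methylidene-5αH-hydroazulene-4β,9α-diol
Product: 25 target, 4β,9α-dihydroxy-4α-isopropyl-1β-methyl-8-methylidene-5αH-hydroazulen-6α-yl 4-hydroxy-3-methoxybenzoate (1R,4R,5S,6S,9S in route numbering)
Conditions: Bu4NF, AcOH, THF, 0 °C
Reagents that add atoms: none
Why: Fluoride cleavage of the aryl silyl ether (Bu4NF buffered with AcOH) is fast at 0 °C and spares the vanillate ester, the allylic alcohol, the tertiary alcohol and the exocyclic alkene, so that the target is released without touching any stereocentre.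

**Compound list**

1 | (S)-(+)-terpinen-4-ol, (1S)-4-methyl-1-(propan-2-yl)cyclohex-3-en-1-ol | C1C=C(C)CC[C@@]1(O)C(C)C | starting material
2 | (S)-terpinen-4-ol triethylsilyl ether | C1C=C(C)CC[C@@]1(O[Si](CC)(CC)CC)C(C)C | intermediate
3 | ozonide of 2 (1,2,4-trioxolane across the former ring C=C; epimers at the two acetal carbons) | CC12CC[C@@](O[Si](CC)(CC)CC)(C(C)C)CC(OO1)O2 | intermediate (not isolated)
4 | (3S)-6-oxo-3-(propan-2-yl)-3-(triethylsilyloxy)heptanal | CC(=O)CC[C@@](CC=O)(O[Si](CC)(CC)CC)C(C)C | intermediate
5 | (5R)-2-methyl-5-(propan-2-yl)-5-(triethylsilyloxy)cyclopent-1-ene-1-carbaldehyde | O=CC1=C(C)CC[C@@]1(O[Si](CC)(CC)CC)C(C)C | intermediate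
6 | (4-bromobut-1-yn-1-yl)trimethylsilane | C[Si](C)(C)C#CCCBr | starting material
7 | [4-(trimethylsilyl)but-3-yn-1-yl]magnesium bromide | C[Si](C)(C)C#CCC[Mg]Br | intermediate (not isolated)
8 | 1-[(5R)-2-methyl-5-(propan-2-yl)-5-(triethylsilyloxy)cyclopent-1-en-1-yl]-5-(trimethylsilyl)pent-4-yn-1-ol, both carbinol epimers | C[Si](C)(C)C#CCCC(O)C1=C(C)CC[C@@]1(O[Si](CC)(CC)CC)C(C)C | intermediate
9 | 1-[(5R)-2-methyl-5-(propan-2-yl)-5-(triethylsilyloxy)cyclopent-1-en-1-yl]-5-(trimethylsilyl)pent-4-yn-1-one | C[Si](C)(C)C#CCCC(=O)C1=C(C)CC[C@@]1(O[Si](CC)(CC)CC)C(C)C | intermediate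
10 | 1-[(5R)-2-methyl-5-(propan-2-yl)-5-(triethylsilyloxy)cyclopent-1-en-1-yl]pent-4-yn-1-one | C#CCCC(=O)C1=C(C)CC[C@@]1(O[Si](CC)(CC)CC)C(C)C | intermediate
11 | 5-[(5R)-2-methyl-5-(propan-2-yl)-5-(triethylsilyloxy)cyclopent-1-en-1-yl]-5-oxopent-1-en-2-yl acetate (acylcyclopentene with tethered enol acetate) | C=C(OC(C)=O)CCC(=O)C1=C(C)CC[C@@]1(O[Si](CC)(CC)CC)C(C)C | intermediate
12 | tricyclic photoadduct: 9-acetoxy cyclobutane C1–C10–C9–C5 cis-fused to the cyclopentane C1–C5 and to the cyclopentanone C5–C9, C9 and C10 on the α face, 4β-triethylsilyloxy | CC(=O)O[C@]12CCC(=O)[C@@]13[C@](C)(CC[C@@]3(O[Si](CC)(CC)CC)C(C)C)C2 | intermediate (not isolated)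
13 | tertiary cyclobutanol from 12 (acetyl removed) | O[C@]12CCC(=O)[C@@]13[C@](C)(CC[C@@]3(O[Si](CC)(CC)CC)C(C)C)C2 | intermediate (not isolated)
14 | trans-fused 4β-(triethylsilyloxy)-4α-isopropyl-1β-methyl-5αH-hydroazulene-6,9-dione | C1CC(=O)[C@@H]2[C@](C)(CC[C@@]2(O[Si](CC)(CC)CC)C(C)C)CC1=O | intermediate
15 | trans-fused 4β-hydroxy-4α-isopropyl-1β-methyl-5αH-hydroazulene-6,9-dione | C1CC(=O)[C@@H]2[C@](C)(CC[C@@]2(O)C(C)C)CC1=O | intermediate
16 | 4β,6α-dihydroxy-4α-isopropyl-1β-methyl-5αH-hydroazulen-9-one | O=C1CC[C@H](O)[C@@H]2[C@](C)(CC[C@@]2(O)C(C)C)C1 | intermediate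
17 | vanillic acid | COc1cc(C(=O)O)ccc1O | starting material
18 | tert-butyldimethylsilyl 4-(tert-butyldimethylsilyloxy)-3-methoxybenzoate | COc1cc(C(=O)O[Si](C)(C)C(C)(C)C)ccc1O[Si](C)(C)C(C)(C)C | intermediate (not isolated)
19 | 4-(tert-butyldimethylsilyloxy)-3-methoxybenzoic acid | COc1cc(C(=O)O)ccc1O[Si](C)(C)C(C)(C)C | intermediate
20 | 4-(tert-butyldimethylsilyloxy)-3-methoxybenzoyl chloride | COc1cc(C(=O)Cl)ccc1O[Si](C)(C)C(C)(C)C | intermediate (not isolated)
21 | 6α-[4-(tert-butyldimethylsilyloxy)-3-methoxybenzoyloxy]-4β-hydroxy-4α-isopropyl-1β-methyl-5αH-hydroazulen-9-one | O=C1CC[C@H](OC(=O)c2ccc(O[Si](C)(C)C(C)(C)C)c(OC)c2)[C@@H]2[C@](C)(CC[C@@]2(O)C(C)C)C1 | intermediate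
22 | Mannich base of 21: 8-[(diisopropylamino)methyl] ketone, either C8 epimer | CC(C)N(CC1C[C@H](OC(=O)c2ccc(O[Si](C)(C)C(C)(C)C)c(OC)c2)[C@@H]2[C@](C)(CC[C@@]2(O)C(C)C)CC1=O)C(C)C | intermediate (not isolated)
23 | 6α-[4-(tert-butyldimethylsilyloxy)-3-methoxybenzoyloxy]-4β-hydroxy-4α-isopropyl-1β-methyl-8-methylidene-5αH-hydroazulen-9-one | C=C1C[C@H](OC(=O)c2ccc(O[Si](C)(C)C(C)(C)C)c(OC)c2)[C@@H]2[C@](C)(CC[C@@]2(O)C(C)C)CC1=O | intermediate
24 | 6α-[4-(tert-butyldimethylsilyloxy)-3-methoxybenzoyloxy]-4α-isopropyl-1β-methyl-8-methylidene-5αH-hydroazulene-4β,9α-diol | C=C1C[C@H](OC(=O)c2ccc(O[Si](C)(C)C(C)(C)C)c(OC)c2)[C@@H]2[C@](C)(CC[C@@]2(O)C(C)C)C[C@@H]1O | intermediate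
25 | 4β,9α-dihydroxy-4α-isopropyl-1β-methyl-8-methylidene-5αH-hydroazulen-6α-yl 4-hydroxy-3-methoxybenzoate (CNP0330487.1) | C=C1C[C@H](OC(=O)c2ccc(O)c(OC)c2)[C@@H]2[C@](C)(CC[C@@]2(O)C(C)C)C[C@@H]1O | target

**Step count**

Total: 15 steps. Longest linear sequence: 14 steps (steps 1–10 and 12–15, from 1); step 11 is a one-step branch.

**Steps most likely to fail**

Step 8. Three processes can divert it. The triplet diradical may close 1,6 (C5–C10 first) because the acetoxy group stabilises a radical at C9, which gives the crossed adduct that cannot fragment. The alkene may add on the β face if the silyl group does not shield it better than the isopropyl group shields the α face. The C5 enolate may lose silanolate, or stay cis-fused, during the basic fragmentation.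

The fallback forms C1–C10 thermally and sets out from 10. Semi-hydrogenation of the alkyne (H2, Pd/CaCO3 poisoned with Pb(OAc)2, quinoline) should give 1-[(5R)-2-methyl-5-(propan-2-yl)-5-(triethylsilyloxy)cyclopent-1-en-1-yl]pent-4-en-1-one F1. Conjugate addition of (CH2=CH)2CuLi with Me3SiCl (THF, −78 °C), anti to the silyloxy group, then equilibration of C5 with K2CO3 in MeOH, should give the C1-vinyl trans ketone F2. Ring-closing metathesis with the second-generation Grubbs catalyst (CH2Cl2, 40 °C) joins the vinyl carbon (C10) to C9 and should give the trans-fused cyclohept-9-en-6-one F3. Hydroboration–oxidation (BH3·THF, then NaOH, H2O2) places boron on C9, since C10 is neopentylic, and also reduces the C6 ketone, to give the 6,9-diol F4. Dess–Martin oxidation of both carbinols comes back to the route at 14.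

Step 14. Hydride may be delivered to the α face of C9 if the axial C15 methyl overrides the catalyst, or 1,4-reduction of the exocyclic enone may compete.

The fallback uses the substrate bias and then inverts; it sets out from 23. Luche reduction (NaBH4, CeCl3·7H2O, MeOH, −78 °C) should give the 9β-alcohol F5 by attack anti to C15. Mitsunobu esterification with 4-nitrobenzoic acid (PPh3, diisopropyl azodicarboxylate, THF) inverts C9 to the 9α-(4-nitrobenzoate) F6. K2CO3 in MeOH at 0 °C then removes the aryl silyl ether first, the resulting phenoxide protecting the vanillate from methanolysis, and the activated nitrobenzoate second. This comes back to the route at 25.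

Step 10. Ligand exchange at the hindered tertiary hydroxyl may be slow, so that undirected hydride attack from the α face of C6, or slow reduction at C9, competes with the internal delivery.

The fallback relies on thermodynamic control and sets out from 14. The C9 ketone, flanked by two methylene groups, is ketalised selectively (1,2-bis(trimethylsilyloxy)ethane, Me3SiOTf cat., CH2Cl2, −78 °C) to the 9,9-ethylenedioxy 6-ketone F7. Dissolving-metal reduction (Li, liquid NH3, THF, −78 °C, then NH4Cl) should give the more stable equatorial 6α-alcohol F8. Aqueous HCl in THF removes the dioxolane and the triethylsilyl ether together and comes back to the route at 16.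

**Further compounds**

F1 | step 8 | 1-[(5R)-2-methyl-5-(propan-2-yl)-5-(triethylsilyloxy)cyclopent-1-en-1-yl]pent-4-en-1-one | C=CCCC(=O)C1=C(C)CC[C@@]1(O[Si](CC)(CC)CC)C(C)C
F2 | step 8 | 1-[1α-vinyl-1β-methyl-4α-isopropyl-4β-(triethylsilyloxy)cyclopent-5β-yl]pent-4-en-1-one (5αH, route numbering) | C=CCCC(=O)[C@@H]1[C@@](C)(C=C)CC[C@@]1(O[Si](CC)(CC)CC)C(C)C
F3 | step 8 | trans-fused 4β-(triethylsilyloxy)-4α-isopropyl-1β-methyl-5αH-hydroazul-9-en-6-one | O=C1CCC=C[C@@]2(C)CC[C@@](O[Si](CC)(CC)CC)(C(C)C)[C@H]12
F4 | step 8 | trans-fused 4β-(triethylsilyloxy)-4α-isopropyl-1β-methyl-5αH-hydroazulene-6,9-diol, epimers at C6 and C9 | OC1CCC(O)C[C@@]2(C)CC[C@@](O[Si](CC)(CC)CC)(C(C)C)[C@H]12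
F5 | step 14 | 9β-epimer of 24 | C=C1C[C@H](OC(=O)c2ccc(O[Si](C)(C)C(C)(C)C)c(OC)c2)[C@@H]2[C@](C)(CC[C@@]2(O)C(C)C)C[C@H]1O
F6 | step 14 | 9α-(4-nitrobenzoate) of 24 | C=C1C[C@H](OC(=O)c2ccc(O[Si](C)(C)C(C)(C)C)c(OC)c2)[C@@H]2[C@](C)(CC[C@@]2(O)C(C)C)C[C@@H]1OC(=O)c1ccc(cc1)[N+](=O)[O-]
F7 | step 10 | 9,9-ethylenedioxy derivative of 14 (C9 dioxolane, C6 ketone) | O=C1CCC2(OCCO2)C[C@@]3(C)CC[C@@](O[Si](CC)(CC)CC)(C(C)C)[C@H]13
F8 | step 10 | 9,9-ethylenedioxy-4β-(triethylsilyloxy)-4α-isopropyl-1β-methyl-5αH-hydroazulen-6α-ol | O[C@H]1CCC2(OCCO2)C[C@@]3(C)CC[C@@](O[Si](CC)(CC)CC)(C(C)C)[C@H]13
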